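The synthesis rests on disconnecting the C1–C10 bond of ring A (C1–C5, C10), so that ring C, the seven-membered ring B and the 19,6-enol lactone are assembled first. The key step is an intramolecular Prins cyclisation of a C1 aldehyde, carried on the quaternary C4 of the lactone, onto the C10=C20 styrenyl bond of ring B. The C20 cation is benzylic to the electron-rich ring C and can only lose H-10, so one operation closes ring A, restores the C10=C20 alkene and sets the C1 carbinol. The precursor is a tricyclic benzocycloheptatriene enol lactone whose C4 and C5 stereocentres derive from (R)-5-(hydroxymethyl)butyrolactone.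

Key step: step 17

Remark on numbering: C1–C20 are the icetexane positions of the target (ring A: C1–C5, C10; ring B: C5–C10, C20; ring C: C8, C9, C11–C14; lactone C19(=O)–O–C6). In furanones 8–22 the ring positions 2, 3, 4, 5 and the exocyclic carbon are the future C19, C4, C5, C6 and C7.

Remark on mixtures: 22 and 23 are carried as both C7 epimers, and 11 and 12 as C3 epimers; these centres are erased in steps 15 and 7.

Step 1
Reactants: 1 1,2,4-trimethoxybenzene
Product: 3 2-(2,3,6-trimethoxyphenyl)propan-2-ol, via aryllithium 2 (not isolated)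
Conditions: n-BuLi, THF, 0 °C; then acetone, −78 °C → rt; H2O
Reagents that add atoms: acetone CC(C)=O
Why: Directed ortho-metalation removes the ring proton flanked by two methoxy groups, and the aryllithium should add to acetone.

Step 2
Reactants: 3 2-(2,3,6-trimethoxyphenyl)propan-2-ol
Product: 4 2-isopropyl-1,3,4-trimethoxybenzene
Conditions: Et3SiH, CF3CO2H, CH2Cl2, 0 °C → rt
Reagents that add atoms: none
Why: Ionic hydrogenation: the tertiary benzylic alcohol ionises to a cation stabilised by two ortho-methoxy groups and Et3SiH delivers hydride.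

Step 3
Reactants: 4 2-isopropyl-1,3,4-trimethoxybenzene
Product: 5 1-bromo-3-isopropyl-2,4,5-trimethoxybenzene
Conditions: N-bromosuccinimide, MeCN, 0 °C → rt
Reagents that add atoms: N-bromosuccinimide O=C1CCC(=O)N1Br
Why: Electrophilic aromatic bromination should occur at the free position para to one methoxy group and ortho to another (future C8), since the other free position is para only to the isopropyl group.

Step 4
Reactants: 5 1-bromo-3-isopropyl-2,4,5-trimethoxybenzene
Product: 6 2-bromo-4-isopropyl-3,5,6-trimethoxybenzaldehyde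
Conditions: Cl2CHOMe, TiCl4, CH2Cl2, −20 → 0 °C; then H2O
Reagents that add atoms: dichloromethyl methyl ether COC(Cl)Cl; water O
Why: Rieche formylation at the single remaining ring position (future C9), activated by the adjacent methoxy group, followed by hydrolysis of the α-chloro ether to the aldehyde.

Step 5
Reactants: 6 2-bromo-4-isopropyl-3,5,6-trimethoxybenzaldehyde
Product: 7 1-bromo-3-isopropyl-2,4,5-trimethoxy-6-vinylbenzene
Conditions: Ph3PCH3Br, KOtBu, THF, 0 °C → rt
Reagents that add atoms: methyltriphenylphosphonium bromide C[P+](c1ccccc1)(c1ccccc1)c1ccccc1.[Br-]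
Why: Wittig methylenation of the aryl aldehyde with the unstabilised ylide Ph3P=CH2 should give the styrene needed for ring B.

Step 6
Reactants: 8 (R)-5-(hydroxymethyl)dihydrofuran-2(3H)-one
Product: 9 (R)-5-[(tert-butyldiphenylsilyloxy)methyl]dihydrofuran-2(3H)-one
Conditions: tBuPh2SiCl, imidazole, CH2Cl2, rt
Reagents that add atoms: tert-butyl(chloro)diphenylsilane CC(C)(C)[Si](Cl)(c1ccccc1)c1ccccc1
Why: Silylation of the primary alcohol; the bulky silyl ether later shields one face of the butenolide.

Step 7
Reactants: 9 (R)-5-[(tert-butyldiphenylsilyloxy)methyl]dihydrofuran-2(3H)-one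
Product: 13 (R)-5-[(tert-butyldiphenylsilyloxy)methyl]furan-2(5H)-one, via lithium enolate 10 (not isolated), via phenylselanyl lactone 11 (not isolated), via selenoxide 12 (not isolated)
Conditions: LiN(iPr)2, THF, −78 °C; PhSeBr; then 30% H2O2, CH2Cl2, 0 °C → rt
Reagents that add atoms: none
Why: α-Selenenylation of the lactone enolate and selenoxide syn-elimination should give the butenolide without touching the C6 stereocentre.

Step 8
Reactants: 13 (R)-5-[(tert-butyldiphenylsilyloxy)methyl]furan-2(5H)-one
Product: 14 (4S,5R)-5-[(tert-butyldiphenylsilyloxy)methyl]-4-vinyldihydrofuran-2(3H)-one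
Conditions: CH2=CHMgBr, CuI, THF–Me2S, −78 → −40 °C; H2O
Reagents that add atoms: vinylmagnesium bromide C=C[Mg]Br
Why: Copper-mediated 1,4-addition of the vinyl Grignard reagent anti to the bulky γ-silyloxymethyl group sets C5, with the vinyl group (future C10=C20) trans to C7.

Step 9
Reactants: 14 (4S,5R)-5-[(tert-butyldiphenylsilyloxy)methyl]-4-vinyldihydrofuran-2(3H)-one
Product: 16 (3R,4R,5R)-5-[(tert-butyldiphenylsilyloxy)methyl]-3-(3,3-dimethoxypropyl)-4-vinyldihydrofuran-2(3H)-one, via lithium enolate 15 (not isolated)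
Conditions: LiN(iPr)2, THF, −78 °C; then BrCH2CH2CH(OMe)2, DMPU, −78 → −20 °C
Reagents that add atoms: 3-bromo-1,1-dimethoxypropane COC(CCBr)OC
Why: SN2 alkylation of the lactone enolate anti to the β-vinyl group installs the C3–C2–C1 chain as its dimethyl acetal; the C4 configuration formed here is re-set in step 10.

Step 10
Reactants: 16 (3R,4R,5R)-5-[(tert-butyldiphenylsilyloxy)methyl]-3-(3,3-dimethoxypropyl)-4-vinyldihydrofuran-2(3H)-one
Product: 18 (3S,4R,5R)-5-[(tert-butyldiphenylsilyloxy)methyl]-3-(3,3-dimethoxypropyl)-3-methyl-4-vinyldihydrofuran-2(3H)-one, via lithium enolate 17 (not isolated)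
Conditions: LiN(iPr)2, THF, −78 °C; then MeI, −78 → −30 °C
Reagents that add atoms: iodomethane CI
Why: Methylation of the tetrasubstituted lactone enolate anti to the β-vinyl group (1,2-induction) places methyl trans and the three-carbon chain cis to the vinyl group, which sets the quaternary C4.

Step 11
Reactants: 18 (3S,4R,5R)-5-[(tert-butyldiphenylsilyloxy)methyl]-3-(3,3-dimethoxypropyl)-3-methyl-4-vinyldihydrofuran-2(3H)-one
Product: 19 (3S,4R,5R)-3-(3,3-dimethoxypropyl)-5-(hydroxymethyl)-3-methyl-4-vinyldihydrofuran-2(3H)-one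
Conditions: Bu4NF, AcOH, THF, 0 °C → rt
Reagents that add atoms: none
Why: Fluoride cleaves the silyl ether, and acetic acid buffers the alkoxide so that it should not attack the lactone.

Step 12
Reactants: 19 (3S,4R,5R)-3-(3,3-dimethoxypropyl)-5-(hydroxymethyl)-3-methyl-4-vinyldihydrofuran-2(3H)-one
Product: 20 (2R,3R,4S)-4-(3,3-dimethoxypropyl)-4-methyl-5-oxo-3-vinyltetrahydrofuran-2-carbaldehyde
Conditions: Dess–Martin periodinane, NaHCO3, CH2Cl2, 0 °C → rt
Reagents that add atoms: none
Why: Dess–Martin oxidation should give the α-acyloxy aldehyde (C7) under buffered conditions that spare the acetal.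

Step 13
Reactants: 7 1-bromo-3-isopropyl-2,4,5-trimethoxy-6-vinylbenzene; 20 (2R,3R,4S)-4-(3,3-dimethoxypropyl)-4-methyl-5-oxo-3-vinyltetrahydrofuran-2-carbaldehyde
Product: 22 (3S,4R,5R)-3-(3,3-dimethoxypropyl)-5-[hydroxy(3-isopropyl-2,4,5-trimethoxy-6-vinylphenyl)methyl]-3-methyl-4-vinyldihydrofuran-2(3H)-one (both C7 epimers), via aryllithium 21 (not isolated)
Conditions: 7, t-BuLi (2 equiv), THF, −78 °C; then 20, −78 °C; H2O
Reagents that add atoms: none
Why: Bromine–lithium exchange followed by 1,2-addition to the aldehyde, which is far more electrophilic than the lactone carbonyl flanked by the quaternary C4; the new C7 centre is uncontrolled and is erased in step 15.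

Step 14
Reactants: 22 (3S,4R,5R)-3-(3,3-dimethoxypropyl)-5-[hydroxy(3-isopropyl-2,4,5-trimethoxy-6-vinylphenyl)methyl]-3-methyl-4-vinyldihydrofuran-2(3H)-one
Product: 23 tricyclic hydroxy lactone (4S,5R,6R; C7 epimers): benzocycloheptadiene ring B with C10=C20, trans-fused at C5–C6 to the γ-lactone
Conditions: second-generation Grubbs catalyst RuCl2(H2IMes)(PCy3)(=CHPh) (10 mol %), toluene (2 mM), 80 °C
Reagents that add atoms: none
Why: Ring-closing olefin metathesis of the styrene and the C5 vinyl group should close ring B as the cis C10=C20 alkene, driven by loss of ethylene.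

Step 15
Reactants: 23 tricyclic hydroxy lactone (4S,5R,6R; C7 epimers)
Product: 24 (4S,5R)-enol lactone dimethyl acetal with C6=C7 and C10=C20
Conditions: Burgess reagent, toluene, 60 °C
Reagents that add atoms: none
Why: Burgess dehydration of the o,p-dimethoxybenzylic alcohol proceeds through an ion pair that can only lose H-6, so both C7 epimers should converge on the C6=C7 enol lactone, its geometry fixed by ring B.

Step 16
Reactants: 24 (4S,5R)-enol lactone dimethyl acetal
Product: 25 (4S,5R)-aldehyde: 3-oxopropyl chain and methyl on C4 of the tricyclic enol lactone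
Conditions: pyridinium p-toluenesulfonate (20 mol %), acetone–H2O 10:1, 40 °C
Reagents that add atoms: water O
Why: Mild acid-catalysed acetal hydrolysis should free the C1 aldehyde while the enol lactone and the skipped triene survive.

Step 17
Reactants: 25 (4S,5R)-aldehyde
Product: 26 (1R,4S,5R)-1-hydroxy-11,12,14-trimethoxyicetexa-6,8,11,13,10(20)-pentaen-19,6-olide
Conditions: Me2AlCl (1.5 equiv), CH2Cl2, −78 → −30 °C; then H2O
Reagents that add atoms: none
Why: Me2AlCl activates the C1 aldehyde, which is attacked by C10 of the C10=C20 styrenyl bond in a stepwise cationic Prins cyclisation; the C20 cation, benzylic to ring C and stabilised by the C11 methoxy group, loses H-10 to restore the C10=C20 alkene, and an Al–Me group takes up the proton as methane so that the product rests as an aluminium alkoxide until work-up. The closest known reaction type is the Me2AlCl-promoted intramolecular Prins (carbonyl-ene type) cyclisation of unsaturated aldehydes to cyclohexanols. Ring A closes in the 6-exo-trig mode with respect to the C10=C20 bond, through a chair-like transition state. The one new stereocentre, C1, is controlled by C4 and C5: the chain is held on the C10 face of the cis-substituted lactone, and the aluminium-bound oxygen should take the equatorial position of the chair, which is the 1β (1R) alcohol. The step needs chemoselectivity for C10=C20 over C6=C7 and a single direction of proton loss; the first is secured because C6=C7 is an enol ester that would demand a seven-membered closure, the second because C20 has no other β-hydrogen.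

Step 18
Reactants: 26 (1R,4S,5R)-1-hydroxy-11,12,14-trimethoxyicetexa-6,8,11,13,10(20)-pentaen-19,6-olide
Product: 27 12-O-methyl derivative of the target
Conditions: (NH4)2Ce(NO3)6 (2.5 equiv), MeCN–H2O 3:1, 0 °C
Reagents that add atoms: water O
Why: Oxidative demethylation of the para-disposed C11 and C14 methoxy groups (two one-electron oxidations by tetravalent cerium with ipso attack of water) should give the para-quinone and leave the C12 methoxy group as a vinylogous ester.

Step 19
Reactants: 27 12-O-methyl derivative of the target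
Product: 28 target
Conditions: BCl3 (2 equiv), CH2Cl2, −78 → −20 °C; then H2O
Reagents that add atoms: none
Why: Lewis-acid ether cleavage: BCl3 chelated between the C11 carbonyl and the C12 methoxy oxygen activates the methyl group for chloride attack, which should unveil the hydroxyquinone without breaking the lactone or carbinol C–O bonds.

Compound list
1 | 1,2,4-trimethoxybenzene | COc1ccc(OC)c(OC)c1 | starting material
2 | (2,3,6-trimethoxyphenyl)lithium | COc1ccc(OC)c(OC)c1[Li] | intermediate (not isolated)
3 | 2-(2,3,6-trimethoxyphenyl)propan-2-ol | COc1ccc(OC)c(OC)c1C(C)(C)O | intermediate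
4 | 2-isopropyl-1,3,4-trimethoxybenzene | COc1ccc(OC)c(OC)c1C(C)C | intermediate
5 | 1-bromo-3-isopropyl-2,4,5-trimethoxybenzene | COc1c(Br)cc(OC)c(OC)c1C(C)C | intermediate
6 | 2-bromo-4-isopropyl-3,5,6-trimethoxybenzaldehyde | COc1c(Br)c(C=O)c(OC)c(OC)c1C(C)C | intermediate
7 | 1-bromo-3-isopropyl-2,4,5-trimethoxy-6-vinylbenzene | COc1c(Br)c(C=C)c(OC)c(OC)c1C(C)C | intermediate
8 | (R)-5-(hydroxymethyl)dihydrofuran-2(3H)-one | O=C1CC[C@H](CO)O1 | starting material
9 | (R)-5-[(tert-butyldiphenylsilyloxy)methyl]dihydrofuran-2(3H)-one | O=C1CC[C@H](CO[Si](c2ccccc2)(c2ccccc2)C(C)(C)C)O1 | intermediate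
10 | lithium enolate of 9 | [Li]OC1=CC[C@H](CO[Si](c2ccccc2)(c2ccccc2)C(C)(C)C)O1 | intermediate (not isolated)
11 | (5R)-5-[(tert-butyldiphenylsilyloxy)methyl]-3-(phenylselanyl)dihydrofuran-2(3H)-one (C3 epimers) | O=C1C([Se]c2ccccc2)C[C@H](CO[Si](c3ccccc3)(c3ccccc3)C(C)(C)C)O1 | intermediate (not isolated)
12 | selenoxide of 11 | O=C1C([Se](=O)c2ccccc2)C[C@H](CO[Si](c3ccccc3)(c3ccccc3)C(C)(C)C)O1 | intermediate (not isolated)
13 | (R)-5-[(tert-butyldiphenylsilyloxy)methyl]furan-2(5H)-one | O=C1C=C[C@H](CO[Si](c2ccccc2)(c2ccccc2)C(C)(C)C)O1 | intermediate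
14 | (4S,5R)-5-[(tert-butyldiphenylsilyloxy)methyl]-4-vinyldihydrofuran-2(3H)-one (4,5-trans) | O=C1C[C@@H](C=C)[C@H](CO[Si](c2ccccc2)(c2ccccc2)C(C)(C)C)O1 | intermediate
15 | lithium enolate of 14 | [Li]OC1=C[C@@H](C=C)[C@H](CO[Si](c2ccccc2)(c2ccccc2)C(C)(C)C)O1 | intermediate (not isolated)
16 | (3R,4R,5R)-5-[(tert-butyldiphenylsilyloxy)methyl]-3-(3,3-dimethoxypropyl)-4-vinyldihydrofuran-2(3H)-one (3,4-trans, 4,5-trans) | O=C1[C@H](CCC(OC)OC)[C@@H](C=C)[C@H](CO[Si](c2ccccc2)(c2ccccc2)C(C)(C)C)O1 | intermediate
17 | lithium enolate of 16 | [Li]OC1=C(CCC(OC)OC)[C@@H](C=C)[C@H](CO[Si](c2ccccc2)(c2ccccc2)C(C)(C)C)O1 | intermediate (not isolated)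
18 | (3S,4R,5R)-5-[(tert-butyldiphenylsilyloxy)methyl]-3-(3,3-dimethoxypropyl)-3-methyl-4-vinyldihydrofuran-2(3H)-one (acetal chain cis to vinyl) | O=C1[C@@](C)(CCC(OC)OC)[C@@H](C=C)[C@H](CO[Si](c2ccccc2)(c2ccccc2)C(C)(C)C)O1 | intermediate
19 | (3S,4R,5R)-3-(3,3-dimethoxypropyl)-5-(hydroxymethyl)-3-methyl-4-vinyldihydrofuran-2(3H)-one | O=C1[C@@](C)(CCC(OC)OC)[C@@H](C=C)[C@H](CO)O1 | intermediate
20 | (2R,3R,4S)-4-(3,3-dimethoxypropyl)-4-methyl-5-oxo-3-vinyltetrahydrofuran-2-carbaldehyde | O=C1[C@@](C)(CCC(OC)OC)[C@@H](C=C)[C@H](C=O)O1 | intermediate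
21 | (3-isopropyl-2,4,5-trimethoxy-6-vinylphenyl)lithium | COc1c([Li])c(C=C)c(OC)c(OC)c1C(C)C | intermediate (not isolated)
22 | (3S,4R,5R)-3-(3,3-dimethoxypropyl)-5-[hydroxy(3-isopropyl-2,4,5-trimethoxy-6-vinylphenyl)methyl]-3-methyl-4-vinyldihydrofuran-2(3H)-one (both C7 epimers) | O=C1[C@@](C)(CCC(OC)OC)[C@@H](C=C)[C@H](C(O)c2c(OC)c(C(C)C)c(OC)c(OC)c2C=C)O1 | intermediate
23 | tricyclic hydroxy lactone (4S,5R,6R; C7 epimers): ring B closed with C10=C20, γ-lactone trans-fused at C5–C6, C4 bearing methyl and the 3,3-dimethoxypropyl chain | O=C1[C@@](C)(CCC(OC)OC)[C@H]2C=Cc3c(OC)c(OC)c(C(C)C)c(OC)c3C(O)[C@@H]2O1 | intermediate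
24 | (4S,5R)-enol lactone dimethyl acetal (C6=C7, C10=C20) | O=C1[C@@](C)(CCC(OC)OC)[C@H]2C=Cc3c(OC)c(OC)c(C(C)C)c(OC)c3C=C2O1 | intermediate
25 | (4S,5R)-aldehyde (C4 bearing methyl and the 3-oxopropyl chain; C6=C7, C10=C20) | O=C1[C@@](C)(CCC=O)[C@H]2C=Cc3c(OC)c(OC)c(C(C)C)c(OC)c3C=C2O1 | intermediate
26 | (1R,4S,5R)-1-hydroxy-11,12,14-trimethoxyicetexa-6,8,11,13,10(20)-pentaen-19,6-olide | COc1c(C(C)C)c(OC)c(OC)c2c1C=C3OC(=O)[C@@]4(C)CC[C@@H](O)C(=C2)[C@@H]34 | intermediate
27 | 12-O-methyl derivative of the target (1R,4S,5R) | CC(C)C1=C(OC)C(=O)C2=C(C=C3OC(=O)[C@@]4(C)CC[C@@H](O)C(=C2)[C@@H]34)C1=O | intermediate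
28 | target (1R,4S,5R) | CC(C)C1=C(O)C(=O)C2=C(C=C3OC(=O)[C@@]4(C)CC[C@@H](O)C(=C2)[C@@H]34)C1=O | target

Total step count: 19 (arene branch steps 1–5, lactone branch steps 6–12, union in step 13, steps 14–19 after it).
Longest linear sequence: 14 steps (steps 6–19, from lactone 8).

Steps most likely to fail

Step 17 (Prins cyclisation). The C20 benzylic cation may be captured by chloride instead of losing H-10. The product alkoxide may ionise at C1 and eliminate. Facial selectivity at C1 may erode if the C–C bond formation becomes reversible. The fallback sets out from aldehyde 25 and returns to 26 by an intramolecular nitrile oxide cycloaddition. Aldehyde 25 is condensed with NH2OH·HCl and pyridine to the oxime F1. N-Chlorosuccinimide then Et3N converts it into the nitrile oxide F2, which should add across C10=C20 in a (3+2) cycloaddition to the isoxazoline F3 (C1–C10 and O–C20 bonds, ring A closed). Mo(CO)6 in wet MeCN at 80 °C cleaves the N–O bond and the imine hydrolyses to the β-hydroxy ketone F4. MsCl and Et3N dehydrate this to the enone F5, whose C1 ketone is conjugated with C10=C20. Luche reduction (NaBH4, CeCl3·7H2O, MeOH, −78 °C) with axial hydride delivery from the α-face should then give the equatorial 1β-alcohol 26.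

Step 14 (ring-closing metathesis). Initiation at the ortho,ortho-disubstituted styrene may be slow, and closing a seven-membered ring trans-fused to the lactone is strained, so oligomerisation may compete. The fallback sets out from 22 and returns to 23 by reductive carbonyl coupling. Both vinyl groups are cleaved with OsO4 (cat.), NaIO4 and 2,6-lutidine in dioxane–H2O to the dialdehyde F6. An intramolecular McMurry coupling (TiCl4, Zn, pyridine, THF, reflux, high dilution) should then form the C10=C20 bond of ring B directly.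

Step 19 (O-demethylation). The Lewis acid may ionise the allylic C1 alcohol or open the enol lactone before the methyl ether is cleaved. The fallback sets out from 27 and returns to 28 without a new compound. The vinylogous ester is hydrolysed by conjugate addition of water at C12 and loss of methanol (1 M aqueous H2SO4, THF, 40 °C), which avoids any Lewis acid.

Further compounds
F1 | step 17 | oxime of aldehyde 25 (E/Z) | O=C1[C@@](C)(CCC=NO)[C@H]2C=Cc3c(OC)c(OC)c(C(C)C)c(OC)c3C=C2O1
F2 | step 17 | nitrile oxide from F1 | O=C1[C@@](C)(CCC#[N+][O-])[C@H]2C=Cc3c(OC)c(OC)c(C(C)C)c(OC)c3C=C2O1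
F3 | step 17 | isoxazoline (C1=N–O–C20, C1–C10 bond; C10 and C20 configuration not defined) | COc1c(C(C)C)c(OC)c(OC)c2c1C=C3OC(=O)[C@@]4(C)CCC5=NOC2C5[C@@H]34
F4 | step 17 | β-hydroxy ketone (C1 ketone, C20 hydroxyl; C10 and C20 configuration not defined) | COc1c(C(C)C)c(OC)c(OC)c2c1C=C3OC(=O)[C@@]4(C)CCC(=O)C(C2O)[C@@H]34
F5 | step 17 | enone (C1 ketone conjugated with C10=C20) | COc1c(C(C)C)c(OC)c(OC)c2c1C=C3OC(=O)[C@@]4(C)CCC(=O)C(=C2)[C@@H]34
F6 | step 14 | dialdehyde from 22 (C7 epimers) | O=C1[C@@](C)(CCC(OC)OC)[C@@H](C=O)[C@H](C(O)c2c(OC)c(C(C)C)c(OC)c(OC)c2C=O)O1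
F0 | step 19 | none | none
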